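Amber, ochre and teal each receive the same 0.062 M of substrate and 2.50 equiv of reagent, so what can differ between them is how long the two spend together.

| flask | substrate | reagent | remark | time |
|---|---|---|---|---|
| autumn | 0.062 M | 2.5 equiv | run made earlier |  |
| dawn | 0.031 M | 2.5 equiv | run made earlier |  |
| midnight | 0.12 M | 2.5 equiv | run made earlier |  |
| amber | 0.062 M | 2.50 equiv (fed, over 25 h) | all else is in the flask from the start; the feed brings no volume worth counting | 40 h |
| ochre | 0.062 M | 2.50 equiv | everything together at the start | 40 h |
| teal | 0.062 M (fed, over 25 h) | 2.50 equiv | all else is in the flask from the start; the feed brings no volume worth counting | 40 h |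

| run | time / h | bis adduct / % |
|---|---|---|
| autumn | 6.00 | 0.2 |
| autumn | 12.0 | 4.0 |
| autumn | 15.0 | 4.3 |
| autumn | 25.0 | 10.0 |
| autumn | 30.0 | 14.5 |
| autumn | 40.0 | 20.6 |
| dawn | 2.00 | 0 |
| dawn | 6.00 | 0.1 |
| dawn | 12.0 | 1.0 |
| dawn | 15.0 | 1.3 |
| dawn | 25.0 | 3.8 |
| dawn | 30.0 | 4.5 |
| dawn | 40.0 | 7.5 |
| midnight | 6.00 | 3.6 |
| midnight | 12.0 | 9.2 |
| midnight | 15.0 | 13.0 |
| midnight | 25.0 | 25.6 |
| midnight | 30.0 | 30.0 |
| midnight | 40.0 | 40.2 |

(standard deviation of a reading: 0.5 percentage points)



- which flask leads in amount of bis adduct, in percent of the substrate charged ("all alike" within 1.5 percentage points) (amber / ochre / teal / all alike)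
- how much bis adduct is there at the end, in percent of the substrate charged: amber
- how much bis adduct is there at the end, in percent of the substrate charged: ochre
- how much bis adduct is there at the end, in percent of the substrate charged: teal

Dawn at 30.0 h reads 4.5%, and autumn, at twice the concentration for half the time, reads 4.3%, so the curve runs on [substrate] times time and autumn can serve you as a clock for these flasks. Ochre repeats autumn, which gives the ceiling, 20.6%; the floor is autumn at 15.0 h, 4.3%, as if the feed had arrived whole at its end.

To tighten the bracket you treat the steps as pseudo-first-order, with [reagent] integrated over time as their clock. In amber [reagent] climbs in a straight line during the feed, so, neglecting what reacts, you get the effective time, the time at full charge that gives the same integral, 27.5 h. Autumn between 25.0 h and 30.0 h then puts amber at 12.2%. In teal the fed substrate has ages from 15.0 h to 40 h, with the same mean, and averaging autumn over those ages gives 12.3%.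

The forecast puts ochre first at 20.5%, with teal at 14% and amber at 13%, of which flask it says “the integrated reagent exposure is lower”. Both fed values lie inside the bracket, above the figures reckoned here.

The flasks give 12.1% in amber, 20.1% in ochre and 12.5% in teal, so ochre leads.

    substrate + reagent → mono adduct (k = 0.00223 M⁻¹ min⁻¹)
    reagent + bis adduct → tris adduct (k = 8.24 × 10⁻⁵ M⁻¹ min⁻¹)
    reagent + mono adduct → bis adduct (k = 0.00316 M⁻¹ min⁻¹)
    reagent + tris adduct → tetra adduct (k = 0.00403 M⁻¹ min⁻¹)

Amber lands 0.10 percentage points below the effective-time figure, and teal 0.20 points above its average. Now take the neighbour, amber with 0.11 M of substrate and the same 27.5 h: its [substrate] times 27.5 h equals midnight's concentration held for 25.2 h, beside midnight's reading of 25.6% at 25.0 h. That neighbour gives 25.1% of bis adduct, with 44.1% still substrate.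

Readings and results are simulated with constants of no real substance; noise was put on by code.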